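**Plan**

- Cuts, last to first: O1–C8a (aryl ether of ring C), C2–C3 (aldol), C4–C4a (aryl ketone), C6–geranyl. O1 sits on the sp2 carbon C8a of ring A, para to the geranyl carbon C6, so C8a can start as the bromine-bearing carbon of symmetrical 5-bromoresorcinol and only the 6-geranyl isomer can arise.
- Forward: ring A is dressed first (MOM ethers, geranyl between them, acetyl next to bromine), the ring B aldehyde is joined by aldol, the two chain oxygens are told apart, and ring C is closed by palladium-catalysed O-arylation. Desilylation, oxidation at C4 and MOM removal finish the synthesis.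
- Stereochemistry: C2 (S) is set by a reagent-controlled diisopinocampheylboron aldol and its C–O bond is never broken afterwards. C4 is a temporary centre, set anti by Evans–Tishchenko reduction and erased by the late oxidation.

Key step: step 9

Remark: the sense of the boron aldol rests on the empirical facial preference of diisopinocampheylboron enolates of methyl ketones, taken here as Si-face attack on the aldehyde with (+)-Ipc2BCl; should the carbinol prove to be R, (−)-Ipc2BCl is used instead and nothing else changes.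

Step 1
Reactants: 1 5-bromoresorcinol
Product: 2 1-bromo-3,5-bis(methoxymethoxy)benzene
Conditions: MOMCl, iPr2NEt, CH2Cl2, 0 °C to rt
Reagents that add atoms: chloromethyl methyl ether, COCCl
Why: O-alkylation of both phenols with the chloromethyl ether (MOM protection) gives acetals that survive the bases used later and direct the ring metalations.

Step 2
Reactants: 2 1-bromo-3,5-bis(methoxymethoxy)benzene; 3 geranyl bromide
Product: 5 5-bromo-2-geranyl-1,3-bis(methoxymethoxy)benzene, via aryllithium 4 (not isolated)
Conditions: LiN(iPr)2, THF, −78 °C; then 3, −78 °C to rt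
Reagents that add atoms: none
Why: A lithium amide, unlike an alkyllithium, leaves the C–Br bond alone and should remove the proton flanked by both acetal oxygens (directed ortho-metalation at the doubly chelated position para to bromine), and the aryllithium is alkylated at the primary allylic carbon of 3 by SN2 displacement with the E alkene untouched.

Step 3
Reactants: 5 5-bromo-2-geranyl-1,3-bis(methoxymethoxy)benzene; 6 N-methoxy-N-methylacetamide
Product: 8 1-[2-bromo-5-geranyl-4,6-bis(methoxymethoxy)phenyl]ethan-1-one, via aryllithium 7 (not isolated)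
Conditions: lithium 2,2,6,6-tetramethylpiperidide, THF, −78 °C; then 6, −78 °C; H2O
Reagents that add atoms: none
Why: The only ring C–H left (two equivalent positions flanked by Br and OMOM) is removed by directed ortho-metalation at −78 °C, where the ortho-bromoaryllithium should keep its LiBr, and the Weinreb ketone synthesis stops at the methyl ketone because the chelated tetrahedral adduct survives until the quench.

Step 4
Reactants: 9 4-hydroxybenzaldehyde
Product: 10 4-(methoxymethoxy)benzaldehyde
Conditions: MOMCl, iPr2NEt, CH2Cl2, 0 °C to rt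
Reagents that add atoms: chloromethyl methyl ether, COCCl
Why: MOM protection by O-alkylation removes the acidic phenol proton before the boron aldol and matches the protecting groups of ring A.

Step 5
Reactants: 8 1-[2-bromo-5-geranyl-4,6-bis(methoxymethoxy)phenyl]ethan-1-one; 10 4-(methoxymethoxy)benzaldehyde
Product: 12 (3S)-1-[2-bromo-5-geranyl-4,6-bis(methoxymethoxy)phenyl]-3-hydroxy-3-[4-(methoxymethoxy)phenyl]propan-1-one, via boron enolate 11 (not isolated)
Conditions: (+)-Ipc2BCl, Et3N, Et2O, −78 to 0 °C; then 10, −78 to −20 °C; H2O2, MeOH, pH 7 buffer, 0 °C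
Reagents that add atoms: none
Why: Paterson boron aldol, in which (+)-Ipc2BCl and Et3N convert the methyl ketone into its diisopinocampheylboron enolate, which adds to 10 through a cyclic six-membered boron transition state whose chiral ligands should expose the Si face of the aldehyde, setting the 3S carbinol that becomes C2 of the flavanone.

Step 6
Reactants: 12 (3S)-1-[2-bromo-5-geranyl-4,6-bis(methoxymethoxy)phenyl]-3-hydroxy-3-[4-(methoxymethoxy)phenyl]propan-1-one
Product: 13 (1S,3S)-3-[2-bromo-5-geranyl-4,6-bis(methoxymethoxy)phenyl]-3-hydroxy-1-[4-(methoxymethoxy)phenyl]propyl acetate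
Conditions: SmI2 (cat.), CH3CHO (excess), THF, −10 °C
Reagents that add atoms: acetaldehyde, CC=O
Why: Evans–Tishchenko reduction, in which the samarium-bound hemiacetal formed from the carbinol and acetaldehyde delivers its hydride intramolecularly to the ketone through a chair-like six-membered transition state, setting the new carbinol (3S, the later C4) anti to the existing centre and leaving that oxygen as its acetate, so the two oxygens are differentiated in one operation.

Step 7
Reactants: 13 (1S,3S)-3-[2-bromo-5-geranyl-4,6-bis(methoxymethoxy)phenyl]-3-hydroxy-1-[4-(methoxymethoxy)phenyl]propyl acetate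
Product: 14 (1S,3S)-3-[2-bromo-5-geranyl-4,6-bis(methoxymethoxy)phenyl]-3-(tert-butyldimethylsilyloxy)-1-[4-(methoxymethoxy)phenyl]propyl acetate
Conditions: TBSOTf, 2,6-lutidine, CH2Cl2, −78 to 0 °C
Reagents that add atoms: tert-butyldimethylsilyl trifluoromethanesulfonate, CC(C)(C)[Si](C)(C)OS(=O)(=O)C(F)(F)F
Why: Silylation with the silyl triflate and a hindered pyridine base is forceful enough for the benzylic alcohol flanked by Br and OMOM, while at low temperature the acetate, the acetals and the alkenes should stay untouched.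

Step 8
Reactants: 14 (1S,3S)-3-[2-bromo-5-geranyl-4,6-bis(methoxymethoxy)phenyl]-3-(tert-butyldimethylsilyloxy)-1-[4-(methoxymethoxy)phenyl]propyl acetate
Product: 15 (1S,3S)-3-[2-bromo-5-geranyl-4,6-bis(methoxymethoxy)phenyl]-3-(tert-butyldimethylsilyloxy)-1-[4-(methoxymethoxy)phenyl]propan-1-ol
Conditions: K2CO3 (cat.), MeOH, 0 °C to rt
Reagents that add atoms: none
Why: Base-catalysed transesterification with methanol removes the acetate without touching the hindered silyl ether, the MOM acetals or the aryl bromide, and frees the C2 hydroxyl with its configuration unchanged.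

Step 9
Reactants: 15 (1S,3S)-3-[2-bromo-5-geranyl-4,6-bis(methoxymethoxy)phenyl]-3-(tert-butyldimethylsilyloxy)-1-[4-(methoxymethoxy)phenyl]propan-1-ol
Product: 16 (2S,4S)-4-(tert-butyldimethylsilyloxy)-6-geranyl-5,7,4′-tris(methoxymethoxy)flavan
Conditions: Pd(OAc)2 (cat.), 2-(di-tert-butylphosphino)-1,1′-binaphthyl (cat.), Cs2CO3, toluene, 80 °C
Reagents that add atoms: none
Why: Zerovalent palladium, formed in the flask from Pd(OAc)2 and the bulky monophosphine, inserts into the C8a–Br bond to give an arylpalladium bromide (divalent palladium); Cs2CO3 deprotonates the C2 carbinol, the alkoxide takes the place of bromide, and C–O reductive elimination forms O1–C8a and returns zerovalent palladium. The closest known reaction type is the Buchwald–Hartwig-type intramolecular etherification of aryl bromides with secondary alcohols, which gives chromans. Ring C closes as a six-membered ring by reductive elimination from a seven-membered aryl(alkoxo)palladium chelate, formally a 6-exo closure at the sp2 carbon C8a. No new stereocentre is formed: the C2–O bond is not broken, so the S configuration from the aldol is retained, and C4 rides through as its silyl ether. The step needs reductive elimination to outrun β-hydride elimination from the alkoxide, which the bulky electron-rich ligand and the chelate ring should secure; the silylated C4 oxygen can neither compete as a nucleophile nor allow elimination or retro-aldol cleavage, and the bromine para to the geranyl carbon admits only the 6-geranyl flavan.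

Step 10
Reactants: 16 (2S,4S)-4-(tert-butyldimethylsilyloxy)-6-geranyl-5,7,4′-tris(methoxymethoxy)flavan
Product: 17 (2S,4S)-6-geranyl-5,7,4′-tris(methoxymethoxy)flavan-4-ol
Conditions: Bu4NF, THF, 0 °C to rt
Reagents that add atoms: none
Why: Fluoride cleaves the Si–O bond (desilylation) and leaves the acetals, the alkenes and the O1–C2 ether bond intact.

Step 11
Reactants: 17 (2S,4S)-6-geranyl-5,7,4′-tris(methoxymethoxy)flavan-4-ol
Product: 18 (2S)-6-geranyl-5,7,4′-tris(methoxymethoxy)flavanone
Conditions: Dess–Martin periodinane, NaHCO3, CH2Cl2, 0 °C to rt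
Reagents that add atoms: none
Why: Dess–Martin oxidation turns the benzylic C4 alcohol into the chromanone carbonyl under buffered, non-basic conditions, so the flavanone should not open by retro-oxa-Michael reaction and C2 stays S.

Step 12
Reactants: 18 (2S)-6-geranyl-5,7,4′-tris(methoxymethoxy)flavanone
Product: 19 bonannione A, (2S)-6-geranyl-5,7,4′-trihydroxyflavanone
Conditions: HCl (dilute, aq.), MeOH, 40 °C
Reagents that add atoms: none
Why: Acid-catalysed acetal exchange with methanol removes the three MOM groups, and the mild conditions are chosen so that the geranyl alkenes are not protonated and the flavanone does not equilibrate with its chalcone, leaving C2 as S.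

**Compound list**

1 | 5-bromoresorcinol | Oc1cc(O)cc(Br)c1 | starting material
2 | 1-bromo-3,5-bis(methoxymethoxy)benzene | COCOc1cc(Br)cc(OCOC)c1 | intermediate
3 | geranyl bromide, (2E)-1-bromo-3,7-dimethylocta-2,6-diene | CC(C)=CCC/C(C)=C/CBr | starting material
4 | [4-bromo-2,6-bis(methoxymethoxy)phenyl]lithium | [Li]c1c(OCOC)cc(Br)cc1OCOC | intermediate
5 | 5-bromo-2-geranyl-1,3-bis(methoxymethoxy)benzene (geranyl = (2E)-3,7-dimethylocta-2,6-dien-1-yl) | COCOc1cc(Br)cc(OCOC)c1C/C=C(\C)CCC=C(C)C | intermediate
6 | N-methoxy-N-methylacetamide | CC(=O)N(C)OC | starting material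
7 | [2-bromo-5-geranyl-4,6-bis(methoxymethoxy)phenyl]lithium | [Li]c1c(Br)cc(OCOC)c(C/C=C(\C)CCC=C(C)C)c1OCOC | intermediate
8 | 1-[2-bromo-5-geranyl-4,6-bis(methoxymethoxy)phenyl]ethan-1-one | CC(=O)c1c(Br)cc(OCOC)c(C/C=C(\C)CCC=C(C)C)c1OCOC | intermediate
9 | 4-hydroxybenzaldehyde | O=Cc1ccc(O)cc1 | starting material
10 | 4-(methoxymethoxy)benzaldehyde | COCOc1ccc(C=O)cc1 | intermediate
11 | enol borinate of 8 carrying the two isopinocampheyl groups of (+)-Ipc2BCl | C=C(OB([C@H]1C[C@H]2C[C@@H]([C@@H]1C)C2(C)C)[C@H]1C[C@H]2C[C@@H]([C@@H]1C)C2(C)C)c1c(Br)cc(OCOC)c(C/C=C(\C)CCC=C(C)C)c1OCOC | intermediate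
12 | (3S)-1-[2-bromo-5-geranyl-4,6-bis(methoxymethoxy)phenyl]-3-hydroxy-3-[4-(methoxymethoxy)phenyl]propan-1-one | O=C(C[C@@H](c1ccc(OCOC)cc1)O)c1c(Br)cc(OCOC)c(C/C=C(\C)CCC=C(C)C)c1OCOC | intermediate
13 | (1S,3S)-3-[2-bromo-5-geranyl-4,6-bis(methoxymethoxy)phenyl]-3-hydroxy-1-[4-(methoxymethoxy)phenyl]propyl acetate (anti) | Brc1cc(OCOC)c(C/C=C(\C)CCC=C(C)C)c(OCOC)c1[C@@H](O)C[C@@H](c1ccc(OCOC)cc1)OC(C)=O | intermediate
14 | (1S,3S)-3-[2-bromo-5-geranyl-4,6-bis(methoxymethoxy)phenyl]-3-(tert-butyldimethylsilyloxy)-1-[4-(methoxymethoxy)phenyl]propyl acetate | Brc1cc(OCOC)c(C/C=C(\C)CCC=C(C)C)c(OCOC)c1[C@@H](O[Si](C)(C)C(C)(C)C)C[C@@H](c1ccc(OCOC)cc1)OC(C)=O | intermediate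
15 | (1S,3S)-3-[2-bromo-5-geranyl-4,6-bis(methoxymethoxy)phenyl]-3-(tert-butyldimethylsilyloxy)-1-[4-(methoxymethoxy)phenyl]propan-1-ol | Brc1cc(OCOC)c(C/C=C(\C)CCC=C(C)C)c(OCOC)c1[C@@H](O[Si](C)(C)C(C)(C)C)C[C@@H](c1ccc(OCOC)cc1)O | intermediate
16 | (2S,4S)-4-(tert-butyldimethylsilyloxy)-6-geranyl-5,7,4′-tris(methoxymethoxy)flavan | CC(C)=CCC/C(C)=C/Cc1c(OCOC)cc2c(c1OCOC)[C@@H](O[Si](C)(C)C(C)(C)C)C[C@@H](c1ccc(OCOC)cc1)O2 | intermediate
17 | (2S,4S)-6-geranyl-5,7,4′-tris(methoxymethoxy)flavan-4-ol | CC(C)=CCC/C(C)=C/Cc1c(OCOC)cc2c(c1OCOC)[C@@H](O)C[C@@H](c1ccc(OCOC)cc1)O2 | intermediate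
18 | (2S)-6-geranyl-5,7,4′-tris(methoxymethoxy)flavanone | CC(C)=CCC/C(C)=C/Cc1c(OCOC)cc2c(c1OCOC)C(=O)C[C@@H](c1ccc(OCOC)cc1)O2 | intermediate
19 | bonannione A, (2S)-6-geranyl-5,7,4′-trihydroxyflavanone | CC(C)=CCC/C(C)=C/Cc1c(O)cc2c(c1O)C(=O)C[C@@H](c1ccc(O)cc1)O2 | target

**Step count**

Total: 12 steps. Longest linear sequence: 11 steps (1 to 19 through steps 1–3 and 5–12); step 4 is the one-step side branch.

**Steps most likely to fail**

Step 5. The isopinocampheyl ligands may discriminate poorly between the aldehyde faces with this hindered aryl methyl ketone enolate, or in the opposite sense to the one assumed, so the optical purity at C2 carried to the target would be insufficient. The fallback sets out from 8 and 10 and comes back at 12. Claisen–Schmidt condensation (KOH, EtOH) should give the chalcone (E)-1-[2-bromo-5-geranyl-4,6-bis(methoxymethoxy)phenyl]-3-[4-(methoxymethoxy)phenyl]prop-2-en-1-one F1. Juliá–Colonna epoxidation with poly-D-leucine, urea–H2O2 and DBU in THF should give the trans epoxy ketone [2-bromo-5-geranyl-4,6-bis(methoxymethoxy)phenyl][(2S,3R)-3-[4-(methoxymethoxy)phenyl]oxiran-2-yl]methanone F2. Reductive cleavage of the Cα–O bond with sodium phenylselenide (from (PhSe)2 and NaBH4, EtOH, AcOH, 0 °C) keeps the Cβ–O bond and should return the 3S hydroxy ketone 12.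

Step 3. The ortho-bromoaryllithium may lose LiBr (aryne formation) before acyl transfer, or the hindered aryllithium may take a proton from the amide instead of adding to it. The fallback sets out from 5 and comes back at 8. Deprotonation with lithium 2,2,6,6-tetramethylpiperidide in the presence of MgCl2 (in situ trapping, THF, −78 °C) converts the lithium species at once into the arylmagnesium chloride [2-bromo-5-geranyl-4,6-bis(methoxymethoxy)phenyl]magnesium chloride F3, which does not eliminate. Addition to acetaldehyde gives the racemic carbinol 1-[2-bromo-5-geranyl-4,6-bis(methoxymethoxy)phenyl]ethan-1-ol F4, and Dess–Martin oxidation gives 8.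

Step 9. β-Hydride elimination from the palladium alkoxide (oxidation of the carbinol with loss of bromine from the arene) may compete, or C–O reductive elimination at the ortho-substituted aryl may be too slow. The fallback changes the halide and the metal; it sets out from 14 and comes back at 16. Aromatic Finkelstein exchange (CuI cat., NaI, trans-N,N′-dimethylcyclohexane-1,2-diamine, dioxane, 110 °C) should give the iodide (1S,3S)-3-[5-geranyl-2-iodo-4,6-bis(methoxymethoxy)phenyl]-3-(tert-butyldimethylsilyloxy)-1-[4-(methoxymethoxy)phenyl]propyl acetate F5. Methanolysis (K2CO3, MeOH) gives the iodo alcohol (1S,3S)-3-[5-geranyl-2-iodo-4,6-bis(methoxymethoxy)phenyl]-3-(tert-butyldimethylsilyloxy)-1-[4-(methoxymethoxy)phenyl]propan-1-ol F6. Ullmann-type intramolecular etherification (CuI, 3,4,7,8-tetramethyl-1,10-phenanthroline, Cs2CO3, toluene, 110 °C) then closes ring C to 16; copper alkoxides are not prone to β-hydride elimination, and the C2–O bond is again untouched.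

Further compounds
F1 | step 5 | (E)-1-[2-bromo-5-geranyl-4,6-bis(methoxymethoxy)phenyl]-3-[4-(methoxymethoxy)phenyl]prop-2-en-1-one | O=C(/C=C/c1ccc(OCOC)cc1)c1c(Br)cc(OCOC)c(C/C=C(\C)CCC=C(C)C)c1OCOC
F2 | step 5 | [2-bromo-5-geranyl-4,6-bis(methoxymethoxy)phenyl][(2S,3R)-3-[4-(methoxymethoxy)phenyl]oxiran-2-yl]methanone | O=C([C@H]1O[C@@H]1c1ccc(OCOC)cc1)c1c(Br)cc(OCOC)c(C/C=C(\C)CCC=C(C)C)c1OCOC
F3 | step 3 | [2-bromo-5-geranyl-4,6-bis(methoxymethoxy)phenyl]magnesium chloride | Cl[Mg]c1c(Br)cc(OCOC)c(C/C=C(\C)CCC=C(C)C)c1OCOC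
F4 | step 3 | rac-1-[2-bromo-5-geranyl-4,6-bis(methoxymethoxy)phenyl]ethan-1-ol | CC(O)c1c(Br)cc(OCOC)c(C/C=C(\C)CCC=C(C)C)c1OCOC
F5 | step 9 | (1S,3S)-3-[5-geranyl-2-iodo-4,6-bis(methoxymethoxy)phenyl]-3-(tert-butyldimethylsilyloxy)-1-[4-(methoxymethoxy)phenyl]propyl acetate | Ic1cc(OCOC)c(C/C=C(\C)CCC=C(C)C)c(OCOC)c1[C@@H](O[Si](C)(C)C(C)(C)C)C[C@@H](c1ccc(OCOC)cc1)OC(C)=O
F6 | step 9 | (1S,3S)-3-[5-geranyl-2-iodo-4,6-bis(methoxymethoxy)phenyl]-3-(tert-butyldimethylsilyloxy)-1-[4-(methoxymethoxy)phenyl]propan-1-ol | Ic1cc(OCOC)c(C/C=C(\C)CCC=C(C)C)c(OCOC)c1[C@@H](O[Si](C)(C)C(C)(C)C)C[C@@H](c1ccc(OCOC)cc1)O
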